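The plan builds the chromone benzene ring (C4a, C5, C6, C7, C8, C8a) last, through the C4a–C5 bond. This ring has an oxygen on every second carbon (C5, C7, C8a), the mark of a pentaketide chain, and the bridging CH2 stands on C6, flanked by the C5 and C7 oxygens. A 4-pyranone carrying a C-benzylated acetoacetate chain is therefore acylated at its own ring carbon C3 by the chain ester, a Claisen closure that delivers the carbocycle, both phenols and the bridge position in one operation. The precursor is a methyl β-keto ester whose α-carbon bears the (3R)-isochromanone as a benzyl group and whose γ-carbon bears the 6-methyl-4-oxopyran-2-yl ring; the lone stereocenter comes from (R)-propylene oxide.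

Key step: step 10

Remark: quenching the lithiated pyranone with a carbonate would stop at the pyranylacetate, so the acetoacetate chain is made by carboxylation and a two-carbon malonate homologation.
Remark: the configuration at C2 of the keto ester chain in the key-step precursor is not controlled and does not matter, because that carbon becomes aromatic C6.
Assumption: methyl 2,4-dihydroxy-3-methylbenzoate, (R)-2-methyloxirane and 2,6-dimethyl-4H-pyran-4-one are bought, and the enantiomeric purity of the target is that of the epoxide.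

Step 1
Reactants: 1 methyl 2,4-dihydroxy-3-methylbenzoate
Product: 2 methyl 2,4-diisopropoxy-3-methylbenzoate
Conditions: 2-bromopropane (4 equiv), K2CO3 (4 equiv), DMF, 80 °C
Reagents that add atoms: 2-bromopropane CC(C)Br
Why: Williamson ether synthesis with excess secondary bromide in hot DMF should alkylate both phenols, the chelated 2-hydroxyl included, while carbonate leaves the methyl ester alone.

Step 2
Reactants: 2 methyl 2,4-diisopropoxy-3-methylbenzoate
Product: 3 N,N-diethyl-2,4-diisopropoxy-3-methylbenzamide
Conditions: AlMe3 (3 equiv), Et2NH (3 equiv), toluene, 0 → 90 °C; then dilute aq. HCl, 0 °C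
Reagents that add atoms: diethylamine CCNCC
Why: Aminolysis of the methyl ester by the aluminium amide Me2AlNEt2 formed in the flask is a reliable ester-to-tertiary-amide conversion that tolerates aryl ethers and installs the directing group needed for step 3.

Step 3
Reactants: 3 N,N-diethyl-2,4-diisopropoxy-3-methylbenzamide; 4 (R)-2-methyloxirane
Product: 8 (3R)-6,8-diisopropoxy-3,7-dimethylisochroman-1-one, via aryllithium 5 (not isolated), via arylmagnesium bromide 6 (not isolated), via hydroxy amide 7 (not isolated)
Conditions: s-BuLi (1.2 equiv), TMEDA, THF, −78 °C; MgBr2·OEt2 (1.5 equiv), −78 → −20 °C; CuBr·SMe2 (10 mol %), 4 (1.5 equiv), −20 → 0 °C; dilute aq. HCl quench; crude 7, p-TsOH·H2O (1.2 equiv), toluene, 110 °C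
Reagents that add atoms: none
Why: Directed ortho metalation occurs at C6, the only free position ortho to the diethylamide, then transmetalation to magnesium and copper-catalysed SN2 opening of the epoxide at its CH2 terminus leave the C–O stereocenter of 4 untouched so that C3 of 8 is R, and acid-catalysed intramolecular alcoholysis of the twisted tertiary benzamide closes the six-membered lactone.

Step 4
Reactants: 8 (3R)-6,8-diisopropoxy-3,7-dimethylisochroman-1-one
Product: 9 (3R)-6,8-diisopropoxy-3,7-dimethyl-1-oxoisochromane-5-carbaldehyde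
Conditions: POCl3 (3 equiv), DMF, 0 → 75 °C; then ice-water
Reagents that add atoms: N,N-dimethylformamide CN(C)C=O; water O
Why: Vilsmeier–Haack formylation can only occur at C5, the single free ring position, which is ortho to the C6 ether and para to the C8 ether, and the reagent is not a chelating Lewis acid so the isopropyl ethers and the lactone should survive.

Step 5
Reactants: 9 (3R)-6,8-diisopropoxy-3,7-dimethyl-1-oxoisochromane-5-carbaldehyde
Product: 10 (3R)-5-(hydroxymethyl)-6,8-diisopropoxy-3,7-dimethylisochroman-1-one
Conditions: NaBH4 (0.6 equiv), THF/MeOH, 0 °C; then dilute aq. HCl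
Reagents that add atoms: none
Why: Borohydride reduction in cold methanol is chemoselective for the aryl aldehyde over the hindered aryl lactone.

Step 6
Reactants: 10 (3R)-5-(hydroxymethyl)-6,8-diisopropoxy-3,7-dimethylisochroman-1-one
Product: 11 (3R)-5-(bromomethyl)-6,8-diisopropoxy-3,7-dimethylisochroman-1-one
Conditions: PBr3 (0.4 equiv), CH2Cl2, 0 °C; used at once
Reagents that add atoms: phosphorus tribromide BrP(Br)Br
Why: The electron-rich primary benzylic alcohol is converted into its bromide through the bromophosphite by SN2 displacement, under conditions cold and short enough to leave the ethers and the lactone intact.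

Step 7
Reactants: 12 2,6-dimethyl-4H-pyran-4-one
Product: 14 (6-methyl-4-oxo-4H-pyran-2-yl)acetic acid, via lithiated pyranone 13 (not isolated)
Conditions: LiN(iPr)2 (1.1 equiv), THF, −78 °C; CO2 (gas, excess), −78 → 0 °C; dilute aq. HCl to pH 2, 0 °C
Reagents that add atoms: carbon dioxide O=C=O
Why: Lateral (vinylogous) deprotonation of a 2-methyl group of the pyranone by a lithium amide followed by carboxylation of the extended enolate is standard anion trapping and should give the acid, which is kept cold because it can decarboxylate on heating.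

Step 8
Reactants: 14 (6-methyl-4-oxo-4H-pyran-2-yl)acetic acid
Product: 16 methyl 4-(6-methyl-4-oxo-4H-pyran-2-yl)-3-oxobutanoate, via acyl imidazolide 15 (not isolated)
Conditions: 1,1'-carbonyldiimidazole (1.1 equiv), THF, 20 °C; Mg(O2CCH2CO2Me)2 (0.6 equiv), 20 → 40 °C; then dilute aq. HCl
Reagents that add atoms: magnesium bis(3-methoxy-3-oxopropanoate) COC(=O)CC(=O)[O-].COC(=O)CC(=O)[O-].[Mg+2]
Why: Masamune–Brooks homologation, in which the acyl imidazolide is C-acylated by neutral magnesium methyl malonate and the adduct decarboxylates on acidic work-up, should build the β-keto ester under conditions mild enough for the CH-acidic pyranylacetyl unit.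

Step 9
Reactants: 16 methyl 4-(6-methyl-4-oxo-4H-pyran-2-yl)-3-oxobutanoate; 11 (3R)-5-(bromomethyl)-6,8-diisopropoxy-3,7-dimethylisochroman-1-one
Product: 18 methyl 2-{[(3R)-6,8-diisopropoxy-3,7-dimethyl-1-oxoisochroman-5-yl]methyl}-4-(6-methyl-4-oxo-4H-pyran-2-yl)-3-oxobutanoate, via sodium enolate 17 (not isolated)
Conditions: NaH (1.0 equiv), THF, 0 °C; then 11 (1.0 equiv), 0 → 20 °C
Reagents that add atoms: none
Why: In this acetoacetic ester alkylation one equivalent of NaH forms the enolate at the most acidic carbon between ketone and ester, and this soft carbon nucleophile should displace the reactive benzylic bromide by SN2, the new C2 centre being formed as a mixture that is erased in step 10.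

Step 10
Reactants: 18 methyl 2-{[(3R)-6,8-diisopropoxy-3,7-dimethyl-1-oxoisochroman-5-yl]methyl}-4-(6-methyl-4-oxo-4H-pyran-2-yl)-3-oxobutanoate
Product: 19 (3R)-5-[(5,7-dihydroxy-2-methyl-4-oxo-4H-chromen-6-yl)methyl]-6,8-diisopropoxy-3,7-dimethylisochroman-1-one
Conditions: Mg(OMe)2 (4 equiv), MeOH/THF, 65 °C; then dilute aq. HCl, 20 °C
Reagents that add atoms: none
Why: Mg(OMe)2 converts the pyranylmethyl ketone of 18 into a magnesium-bound extended enolate that is nucleophilic at pyranone C3 (the future C4a), this carbon adds to the chelated methyl ester, methoxide leaves, and two enolisations turn the new cyclohexane-1,3-dione into the aromatic ring of 19. The closest known reaction type is the biomimetic intramolecular Claisen (Dieckmann-type) condensation by which pyranone-masked poly-β-keto esters are folded into acylphloroglucinols and 5,7-dihydroxychromones. The one new ring, the carbocycle C4a–C5–C6–C7–C8–C8a, closes in the 6-exo-trig mode at the ester carbonyl while the pyranone stays intact. No stereocenter is created: the uncontrolled C2 centre of 18 becomes the sp2 carbon C6 and the remote lactone C3 has no acidic hydrogen. The step needs C-acylation through pyranone C3 to win over aldol addition to the pyranone carbonyl, methoxide opening of the pyranone and retro-Claisen cleavage, and the substrate secures this because the ester is the best electrophile within six-membered reach of the extended enolate, the α-benzyl group disfavours the unproductive fully substituted keto ester enolate, and the chelating divalent magnesium both activates the ester and keeps free methoxide low. Regiochemistry is built in, since pyranone C2 already carries the ring oxygen and must become C8a, which places the benzylated carbon at C6 between the two new hydroxyls, and any methanolysis of the hindered lactone is reversed by the acidic work-up without touching C3.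

Step 11
Reactants: 19 (3R)-5-[(5,7-dihydroxy-2-methyl-4-oxo-4H-chromen-6-yl)methyl]-6,8-diisopropoxy-3,7-dimethylisochroman-1-one
Product: 20 (3R)-5-[(5-hydroxy-7-methoxy-2-methyl-4-oxo-4H-chromen-6-yl)methyl]-6,8-diisopropoxy-3,7-dimethylisochroman-1-one
Conditions: Me2SO4 (1.1 equiv), K2CO3 (1.5 equiv), acetone, 40 °C
Reagents that add atoms: dimethyl sulfate COS(=O)(=O)OC
Why: Williamson methylation with carbonate should differentiate the two chromone phenols because the 5-hydroxyl is locked in a hydrogen bond to the C4 carbonyl and is far less acidic and nucleophilic than the 7-hydroxyl, the usual selectivity of 5,7-dihydroxychromones.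

Step 12
Reactants: 20 (3R)-5-[(5-hydroxy-7-methoxy-2-methyl-4-oxo-4H-chromen-6-yl)methyl]-6,8-diisopropoxy-3,7-dimethylisochroman-1-one
Product: 21 (3R)-6,8-dihydroxy-5-[(5-hydroxy-7-methoxy-2-methyl-4-oxo-4H-chromen-6-yl)methyl]-3,7-dimethylisochroman-1-one (CNP0180307.1)
Conditions: BCl3 (6 equiv), CH2Cl2, −78 → 0 °C; then H2O
Reagents that add atoms: none
Why: Lewis-acid dealkylation with BCl3 should remove the secondary isopropyl aryl ethers by chloride attack on the activated isopropyl group at low temperature while the methyl ether (not ortho to a carbonyl), the lactone and the diarylmethane are retained and no bond to the C3 stereocenter is touched.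

Compound list
1 | methyl 2,4-dihydroxy-3-methylbenzoate | COC(=O)c1ccc(O)c(C)c1O | starting material
2 | methyl 2,4-diisopropoxy-3-methylbenzoate | COC(=O)c1ccc(OC(C)C)c(C)c1OC(C)C | intermediate
3 | N,N-diethyl-2,4-diisopropoxy-3-methylbenzamide | CCN(CC)C(=O)c1ccc(OC(C)C)c(C)c1OC(C)C | intermediate
4 | (R)-2-methyloxirane ((R)-propylene oxide) | C[C@@H]1CO1 | starting material
5 | [2-(diethylcarbamoyl)-3,5-diisopropoxy-4-methylphenyl]lithium | CCN(CC)C(=O)c1c([Li])cc(OC(C)C)c(C)c1OC(C)C | intermediate
6 | bromo[2-(diethylcarbamoyl)-3,5-diisopropoxy-4-methylphenyl]magnesium | CCN(CC)C(=O)c1c([Mg]Br)cc(OC(C)C)c(C)c1OC(C)C | intermediate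
7 | N,N-diethyl-6-[(2R)-2-hydroxypropyl]-2,4-diisopropoxy-3-methylbenzamide | CCN(CC)C(=O)c1c(C[C@@H](C)O)cc(OC(C)C)c(C)c1OC(C)C | intermediate
8 | (3R)-6,8-diisopropoxy-3,7-dimethylisochroman-1-one | CC(C)Oc1cc2C[C@@H](C)OC(=O)c2c(OC(C)C)c1C | intermediate
9 | (3R)-6,8-diisopropoxy-3,7-dimethyl-1-oxoisochromane-5-carbaldehyde | O=Cc1c(OC(C)C)c(C)c(OC(C)C)c2c1C[C@@H](C)OC2=O | intermediate
10 | (3R)-5-(hydroxymethyl)-6,8-diisopropoxy-3,7-dimethylisochroman-1-one | OCc1c(OC(C)C)c(C)c(OC(C)C)c2c1C[C@@H](C)OC2=O | intermediate
11 | (3R)-5-(bromomethyl)-6,8-diisopropoxy-3,7-dimethylisochroman-1-one | BrCc1c(OC(C)C)c(C)c(OC(C)C)c2c1C[C@@H](C)OC2=O | intermediate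
12 | 2,6-dimethyl-4H-pyran-4-one | Cc1cc(=O)cc(C)o1 | starting material
13 | [(6-methyl-4-oxo-4H-pyran-2-yl)methyl]lithium | [Li]Cc1cc(=O)cc(C)o1 | intermediate
14 | (6-methyl-4-oxo-4H-pyran-2-yl)acetic acid | OC(=O)Cc1cc(=O)cc(C)o1 | intermediate
15 | 2-[2-(1H-imidazol-1-yl)-2-oxoethyl]-6-methyl-4H-pyran-4-one | O=C(Cc1cc(=O)cc(C)o1)n1ccnc1 | intermediate
16 | methyl 4-(6-methyl-4-oxo-4H-pyran-2-yl)-3-oxobutanoate | COC(=O)CC(=O)Cc1cc(=O)cc(C)o1 | intermediate
17 | sodium 4-methoxy-1-(6-methyl-4-oxo-4H-pyran-2-yl)-4-oxobut-2-en-2-olate | COC(=O)C=C([O-])Cc1cc(=O)cc(C)o1.[Na+] | intermediate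
18 | methyl 2-{[(3R)-6,8-diisopropoxy-3,7-dimethyl-1-oxoisochroman-5-yl]methyl}-4-(6-methyl-4-oxo-4H-pyran-2-yl)-3-oxobutanoate (mixture at C2 of the chain) | COC(=O)C(Cc1c(OC(C)C)c(C)c(OC(C)C)c2c1C[C@@H](C)OC2=O)C(=O)Cc1cc(=O)cc(C)o1 | intermediate
19 | (3R)-5-[(5,7-dihydroxy-2-methyl-4-oxo-4H-chromen-6-yl)methyl]-6,8-diisopropoxy-3,7-dimethylisochroman-1-one | Cc1cc(=O)c2c(O)c(Cc3c(OC(C)C)c(C)c(OC(C)C)c4c3C[C@@H](C)OC4=O)c(O)cc2o1 | intermediate
20 | (3R)-5-[(5-hydroxy-7-methoxy-2-methyl-4-oxo-4H-chromen-6-yl)methyl]-6,8-diisopropoxy-3,7-dimethylisochroman-1-one | COc1cc2oc(C)cc(=O)c2c(O)c1Cc1c(OC(C)C)c(C)c(OC(C)C)c2c1C[C@@H](C)OC2=O | intermediate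
21 | (3R)-6,8-dihydroxy-5-[(5-hydroxy-7-methoxy-2-methyl-4-oxo-4H-chromen-6-yl)methyl]-3,7-dimethylisochroman-1-one | COc1cc2oc(C)cc(=O)c2c(O)c1Cc1c(O)c(C)c(O)c2c1C[C@@H](C)OC2=O | target

Total step count: 12. Longest linear sequence: 10 steps (steps 1–6 and 9–12 from compound 1); the pyranone branch (steps 7 and 8) joins at step 9.

Steps most likely to fail

Step 10. The extended enolate may instead close by aldol addition to the pyranone carbonyl, the pyranone may be opened by methoxide and refold, or the keto ester may fragment by retro-Claisen cleavage before C-acylation occurs. The fallback forms the diarylmethane bond directly by cross-coupling; it sets out from 11 and comes back at 20. Zinc insertion into 11 (Zn dust, LiCl, THF, 20 °C) should give bromo{[(3R)-6,8-diisopropoxy-3,7-dimethyl-1-oxoisochroman-5-yl]methyl}zinc F1. Purchased 5-hydroxy-7-methoxy-2-methyl-4H-chromen-4-one (eugenin, COc1cc2oc(C)cc(=O)c2c(O)c1) is iodinated ortho to its chelated hydroxyl (benzyltrimethylammonium dichloroiodate, CaCO3, CH2Cl2/MeOH, 20 °C) to 5-hydroxy-6-iodo-7-methoxy-2-methyl-4H-chromen-4-one F2. Negishi coupling of F1 with F2 (Pd(OAc)2, SPhos, THF, 20 → 50 °C), which tolerates the chelated phenol, should give 20, and step 12 follows.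

Step 3. The hindered ortho-amido arylmetal may open the epoxide too slowly, the epoxide may be lost to bromohydrin formation, or the metalated amide may self-condense on warming. The fallback replaces epoxide opening by lateral acylation and carbonyl reduction; it sets out from 3 and comes back at 7. Lithiation of 3 as in step 3 (to 5) and quenching with dimethyl sulfate should give N,N-diethyl-2,4-diisopropoxy-3,6-dimethylbenzamide F3. Lateral lithiation of its new benzylic methyl (s-BuLi, THF, −78 °C) and acylation with N-methoxy-N-methylacetamide should give N,N-diethyl-2,4-diisopropoxy-3-methyl-6-(2-oxopropyl)benzamide F4. Reduction of the methyl ketone with an (R)-selective alcohol dehydrogenase of the Lactobacillus kefir type (NADP+, 2-propanol, buffer, 30 °C) should give 7, which is lactonised as in step 3.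

Step 9. Alkylation may occur at the pyranyl-methylene carbon or on enolate oxygen, a second alkylation or premature base-induced cyclisation of the keto ester may intervene, or the electron-rich benzylic bromide may decompose before it is intercepted. The fallback replaces SN2 alkylation by condensation and conjugate reduction; it sets out from 9 and 16 and comes back at 18, so steps 5 and 6 are not needed. Knoevenagel condensation of 9 with 16 (piperidine, AcOH, toluene, 4 Å sieves, 80 °C) should give methyl 2-{[(3R)-6,8-diisopropoxy-3,7-dimethyl-1-oxoisochroman-5-yl]methylidene}-4-(6-methyl-4-oxo-4H-pyran-2-yl)-3-oxobutanoate F5 as a mixture of alkene isomers. Transfer hydrogenation of its electron-poor double bond with Hantzsch ester (diethyl 2,6-dimethyl-1,4-dihydropyridine-3,5-dicarboxylate, toluene, 60 °C) should give 18.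

Further compounds
F1 | step 10 | bromo{[(3R)-6,8-diisopropoxy-3,7-dimethyl-1-oxoisochroman-5-yl]methyl}zinc | Br[Zn]Cc1c(OC(C)C)c(C)c(OC(C)C)c2c1C[C@@H](C)OC2=O
F2 | step 10 | 5-hydroxy-6-iodo-7-methoxy-2-methyl-4H-chromen-4-one | COc1cc2oc(C)cc(=O)c2c(O)c1I
F3 | step 3 | N,N-diethyl-2,4-diisopropoxy-3,6-dimethylbenzamide | CCN(CC)C(=O)c1c(C)cc(OC(C)C)c(C)c1OC(C)C
F4 | step 3 | N,N-diethyl-2,4-diisopropoxy-3-methyl-6-(2-oxopropyl)benzamide | CCN(CC)C(=O)c1c(CC(C)=O)cc(OC(C)C)c(C)c1OC(C)C
F5 | step 9 | methyl 2-{[(3R)-6,8-diisopropoxy-3,7-dimethyl-1-oxoisochroman-5-yl]methylidene}-4-(6-methyl-4-oxo-4H-pyran-2-yl)-3-oxobutanoate | COC(=O)C(=Cc1c(OC(C)C)c(C)c(OC(C)C)c2c1C[C@@H](C)OC2=O)C(=O)Cc1cc(=O)cc(C)o1
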